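**Retrosynthetic overview**
- Target ⇒ (3R)-β-cryptoxanthin + palmitoleic acid. The ester C–O bond is made last, so the 9Z alkene never meets palladium or heat.
- β-Cryptoxanthin ⇒ ring–chain bond C6–C7. The tosylhydrazone of (4R,6R)-actinol, whose ketone carbon reacts as a nucleophile in its diazo form, is cross-coupled under palladium catalysis with an all-E C31 polyenyl iodide. The same step creates the C5=C6 ring alkene.
- C31 iodide ⇒ β-apo-8'-carotenal by one-carbon iodo-olefination. Hydrazone ⇒ actinol, which supplies C3 (R) from the chiral pool.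
- Rings: none is built. Both six-membered rings are bought, the hydroxylated one in actinol and the other in the apocarotenal.

Assumption: the target is read as the all-E polyene with a 3R carbinol centre and a 9Z acyl chain; (4R,6R)-actinol (industrial zeaxanthin intermediate), β-apo-8'-carotenal (food colourant E 160e) and palmitoleic acid are taken as commercial.

**Route**

Step 1
Reactants: 1 (4R,6R)-4-hydroxy-2,2,6-trimethylcyclohexan-1-one ((4R,6R)-actinol)
Product: 2 N'-[(1E,4R,6R)-4-hydroxy-2,2,6-trimethylcyclohexylidene]-4-methylbenzenesulfonohydrazide (tosylhydrazone of 1)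
Conditions: TsNHNH2 (1.1 equiv), TsOH·H2O (2 mol%), EtOH, 70 °C, 16 h; crystallise
Reagents that add atoms: p-toluenesulfonyl hydrazide, Cc1ccc(cc1)S(=O)(=O)NN
Why: Acid-catalysed tosylhydrazone formation works even on α-quaternary ketones of the camphor type, the C4 carbinol centre is not touched and stays R, and the C6 configuration and the C=N geometry are of no consequence because both are erased in step 3.

Step 2
Reactants: 3 all-E-β-apo-8'-carotenal
Product: 4 (1E,3E,5E,7E,9E,11E,13E,15E,17E)-1-iodo-3,7,12,16-tetramethyl-18-(2,6,6-trimethylcyclohex-1-en-1-yl)octadeca-1,3,5,7,9,11,13,15,17-nonaene (all-E C31 polyenyl iodide)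
Conditions: CrCl2 (8 equiv), CHI3 (3 equiv), 1,4-dioxane/THF 6:1, 0 °C to rt, Ar, dark; plug of deactivated neutral alumina; use at once
Reagents that add atoms: iodoform, C(I)(I)I
Why: Takai iodo-olefination, in which CHI3 and divalent chromium convert the aldehyde carbon into the E-iodoalkene with one added carbon, is mild and chemoselective for enals and leaves the polyene untouched, and any Z isomer at the new bond is corrected by the equilibration in step 3.

Step 3
Reactants: 2 tosylhydrazone of actinol; 4 all-E C31 polyenyl iodide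
Product: 6 all-E-(3R)-β,β-caroten-3-ol (β-cryptoxanthin), via diazoalkane 5 (not isolated)
Conditions: 2 (1.4 equiv), Pd2(dba)3 (2.5 mol%), XPhos (10 mol%), LiOtBu (3.3 equiv), 1,4-dioxane, 90 °C, 4 h, Ar, dark; aq NH4Cl; then n-heptane, reflux, 4 h, dark; crystallise (CH2Cl2/MeOH)
Reagents that add atoms: none
Why: In this Barluenga cross-coupling LiOtBu turns 2 into diazoalkane 5 (Bamford–Stevens), whose carbon, the former electrophilic ketone carbon, now attacks as a nucleophile the alkenyl palladium iodide (divalent palladium) formed from 4 and zerovalent palladium, loss of N2 gives a palladium carbene, migratory insertion of the polyenyl group forges C6–C7, syn β-hydride elimination of the only β-hydrogen (H-5) sets the tetrasubstituted C5=C6 alkene, C3 is a spectator and stays R, and the heptane reflux equilibrates any Z isomers to the all-E polyene.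

Step 4
Reactants: 6 β-cryptoxanthin; 7 (9Z)-hexadec-9-enoic acid (palmitoleic acid)
Product: 8 (3R)-β,β-caroten-3-yl (9Z)-hexadec-9-enoate (target, CNP0382087.1)
Conditions: 7 (1.4 equiv), DCC (1.5 equiv), DMAP (0.2 equiv), CH2Cl2, 0 °C to rt, Ar, dark
Reagents that add atoms: none
Why: Steglich esterification acylates the secondary C3 alcohol through carbodiimide activation of the acid and DMAP acyl transfer without breaking the C3–O bond, so C3 stays R, and the neutral room-temperature conditions leave the 9Z alkene and the all-E polyene unchanged.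

**Compound list**

1 | (4R,6R)-4-hydroxy-2,2,6-trimethylcyclohexan-1-one ((4R,6R)-actinol) | O[C@@H]1C[C@@H](C)C(=O)C(C)(C)C1 | starting material
2 | N'-[(1E,4R,6R)-4-hydroxy-2,2,6-trimethylcyclohexylidene]-4-methylbenzenesulfonohydrazide | O[C@@H]1C[C@@H](C)/C(=N\NS(=O)(=O)c2ccc(C)cc2)C(C)(C)C1 | intermediate
3 | all-E-β-apo-8'-carotenal, (2E,4E,6E,8E,10E,12E,14E,16E)-2,6,11,15-tetramethyl-17-(2,6,6-trimethylcyclohex-1-en-1-yl)heptadeca-2,4,6,8,10,12,14,16-octaenal | O=C/C(C)=C/C=C/C(C)=C/C=C/C=C(C)/C=C/C=C(C)/C=C/C1=C(C)CCCC1(C)C | starting material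
4 | all-E C31 polyenyl iodide, (1E,3E,5E,7E,9E,11E,13E,15E,17E)-1-iodo-3,7,12,16-tetramethyl-18-(2,6,6-trimethylcyclohex-1-en-1-yl)octadeca-1,3,5,7,9,11,13,15,17-nonaene | I/C=C/C(C)=C/C=C/C(C)=C/C=C/C=C(C)/C=C/C=C(C)/C=C/C1=C(C)CCCC1(C)C | intermediate
5 | (1R,5R)-4-diazo-3,3,5-trimethylcyclohexan-1-ol (diazoalkane, not isolated) | O[C@@H]1C[C@@H](C)C(=[N+]=[N-])C(C)(C)C1 | intermediate
6 | all-E-(3R)-β,β-caroten-3-ol (β-cryptoxanthin) | O[C@@H]1CC(C)=C(/C=C/C(C)=C/C=C/C(C)=C/C=C/C=C(C)/C=C/C=C(C)/C=C/C2=C(C)CCCC2(C)C)C(C)(C)C1 | intermediate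
7 | (9Z)-hexadec-9-enoic acid (palmitoleic acid) | CCCCCC/C=C\CCCCCCCC(=O)O | starting material
8 | (3R)-β,β-caroten-3-yl (9Z)-hexadec-9-enoate | CCCCCC/C=C\CCCCCCCC(=O)O[C@@H]1CC(C)=C(/C=C/C(C)=C/C=C/C(C)=C/C=C/C=C(C)/C=C/C=C(C)/C=C/C2=C(C)CCCC2(C)C)C(C)(C)C1 | target

**Step count**
Total steps: 4. Longest linear sequence: 3 steps (1 → 2 → 6 → 8, or 3 → 4 → 6 → 8).

**Steps most likely to fail**

Step 3 (highest risk). The coupling has to build a tetrasubstituted ring alkene from a doubly α-branched diazoalkane. Diazoalkane 5 may collapse by 1,2-hydrogen shift to the simple ring alkene before palladium captures it. The carbene insertion is crowded, and the free alkoxide could reduce the alkenyl palladium species. The closest precedents are α-quaternary cyclic ketone tosylhydrazones carrying a free hydroxyl, which couple under these conditions, but they give trisubstituted alkenes.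

The fallback keeps the ketone carbon as the nucleophile but makes the bond stepwise. It sets out from 1, uses 4, and comes back at 6. Compound 1 is condensed with N2H4·H2O (EtOH, reflux) to the unsubstituted hydrazone (1R,5R)-4-hydrazinylidene-3,3,5-trimethylcyclohexan-1-ol F1. Barton iodination (I2, 1,1,3,3-tetramethylguanidine, Et2O, 0 °C to rt) gives the vinyl iodide (1R)-4-iodo-3,5,5-trimethylcyclohex-3-en-1-ol F2; the alkene can only form toward the methyl-bearing carbon. O-Deprotonation with MeLi, iodine–lithium exchange with t-BuLi (THF, −78 °C), quench with B(OiPr)3 and mild acid work-up give [(4R)-4-hydroxy-2,6,6-trimethylcyclohex-1-en-1-yl]boronic acid F3. Suzuki–Miyaura coupling of this with 4 (Pd(PPh3)4, aqueous TlOH, THF, rt, dark), followed by the same heptane equilibration, delivers 6.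

Step 2. The long polyenal is a deactivated aldehyde, the Takai reaction can give some Z iodide, and 4 is sensitive to light and air.

The fallback replaces the chromium olefination by alkyne hydrometalation, which fixes the E geometry by syn addition. It sets out from 3 and comes back at 4. Ohira–Bestmann homologation of 3 (dimethyl (1-diazo-2-oxopropyl)phosphonate, K2CO3, MeOH/THF, rt) gives the terminal enyne (3E,5E,7E,9E,11E,13E,15E,17E)-3,7,12,16-tetramethyl-18-(2,6,6-trimethylcyclohex-1-en-1-yl)octadeca-3,5,7,9,11,13,15,17-octaen-1-yne F4. Hydrozirconation with Cp2Zr(H)Cl (THF, rt, dark) gives the E-alkenylzirconocene chloride F5 in the flask. Iodinolysis with I2 (1.0 equiv, −78 °C, Na2S2O3 quench) gives 4 with retention.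

Step 4. This is the least risky of the three; step 1 is judged safer still. Carbodiimide activation can stall as the N-acylurea, and the poorly soluble carotenol may acylate slowly.

The fallback uses a preformed acyl chloride instead of in-flask activation. It sets out from 7, uses 6, and comes back at 8. Acid 7 is converted with (COCl)2 and catalytic DMF (CH2Cl2, 0 °C to rt) into (9Z)-hexadec-9-enoyl chloride F6. This acylates 6 in CH2Cl2/pyridine at 0 °C in the dark to give 8.

**Further compounds**

F1 | step 3 | (1R,5R)-4-hydrazinylidene-3,3,5-trimethylcyclohexan-1-ol (unsubstituted hydrazone of 1) | O[C@@H]1C[C@@H](C)C(=NN)C(C)(C)C1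
F2 | step 3 | (1R)-4-iodo-3,5,5-trimethylcyclohex-3-en-1-ol | O[C@@H]1CC(C)=C(I)C(C)(C)C1
F3 | step 3 | [(4R)-4-hydroxy-2,6,6-trimethylcyclohex-1-en-1-yl]boronic acid | O[C@@H]1CC(C)=C(B(O)O)C(C)(C)C1
F4 | step 2 | (3E,5E,7E,9E,11E,13E,15E,17E)-3,7,12,16-tetramethyl-18-(2,6,6-trimethylcyclohex-1-en-1-yl)octadeca-3,5,7,9,11,13,15,17-octaen-1-yne | C#C/C(C)=C/C=C/C(C)=C/C=C/C=C(C)/C=C/C=C(C)/C=C/C1=C(C)CCCC1(C)C
F5 | step 2 | chlorobis(cyclopentadienyl)[(1E)-all-E-C31 polyen-1-yl]zirconium (E-alkenylzirconocene chloride, not isolated) | Cl[Zr](/C=C/C(C)=C/C=C/C(C)=C/C=C/C=C(C)/C=C/C=C(C)/C=C/C1=C(C)CCCC1(C)C)(C2C=CC=C2)C2C=CC=C2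
F6 | step 4 | (9Z)-hexadec-9-enoyl chloride | CCCCCC/C=C\CCCCCCCC(=O)Cl
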